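The route rests on cutting the alkyl C5–O1 bond of the oxolan-2-one ring. C5 sits γ to the C2 carboxyl carbon, so a tert-butyl ester at C2 can reach a leaving group at C5 through a five-membered transition state. The precursor is an open-chain Evans syn-aldol adduct whose C5 carbinol has the configuration opposite to the target. In one operation, O-triflation triggers attack of the ester carbonyl oxygen on C5 with inversion, loss of isobutene and closure of the lactone. This turns the easily made syn aldol into the contra-thermodynamic 4,5-cis, 3,4-trans ring. C3 comes from the chiral pool and C4 from the auxiliary.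

Key step: step 7

Remark: atoms are numbered as in the lactone throughout (O1, C2 carbonyl, C3 methyl-bearing, C4 carboxyl-bearing, C5 chain-bearing), also for open-chain precursors; monoester 4 is assumed to be a catalogue compound (otherwise it is made by asymmetric hydrogenation of 4-methyl itaconate).

Step 1
Reactants: 1 15-hydroxypentadecanoic acid
Product: 2 16-hydroxyhexadecan-2-one
Conditions: MeLi (3.5 equiv), THF, 0 °C to rt; inverse quench into cold 1 M HCl
Reagents that add atoms: methyllithium, [Li]C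
Why: Addition of methyllithium to the lithium carboxylate should stop at the dilithium gem-diolate, which releases the methyl ketone only on acidic quench (classical acid-to-methyl-ketone conversion), the extra equivalent being consumed by the hydroxyl group.

Step 2
Reactants: 2 16-hydroxyhexadecan-2-one
Product: 3 15-oxohexadecanal
Conditions: TEMPO (10 mol %), PhI(OAc)2 (1.1 equiv), CH2Cl2, rt
Reagents that add atoms: none
Why: The oxoammonium-mediated TEMPO/PhI(OAc)2 oxidation should take the primary alcohol to the aldehyde without over-oxidation and leave the ketone untouched.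

Step 3
Reactants: 4 (2S)-4-methoxy-2-methyl-4-oxobutanoic acid
Product: 5 1-tert-butyl 4-methyl (2S)-2-methylbutanedioate
Conditions: isobutene (excess), H2SO4 (cat.), CH2Cl2, sealed vessel, rt
Reagents that add atoms: 2-methylpropene (isobutene), CC(C)=C
Why: Acid-catalysed addition of the carboxylic acid to isobutene (tert-butyl esterification) should not affect the methyl ester or the stereocentre.

Step 4
Reactants: 5 1-tert-butyl 4-methyl (2S)-2-methylbutanedioate
Product: 6 (3S)-4-tert-butoxy-3-methyl-4-oxobutanoic acid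
Conditions: LiOH·H2O (1.05 equiv), THF/H2O 3:1, 0 °C; then 1 M HCl to pH 3
Reagents that add atoms: lithium hydroxide, [Li+].[OH-]
Why: Saponification should be chemoselective for the unhindered methyl ester over the tert-butyl ester, and hydroxide at 0 °C should not enolise the stereocentre next to the tert-butyl ester.

Step 5
Reactants: 6 (3S)-4-tert-butoxy-3-methyl-4-oxobutanoic acid; 7 (4S)-4-benzyl-1,3-oxazolidin-2-one
Product: 9 tert-butyl (2S)-4-[(4S)-4-benzyl-2-oxo-1,3-oxazolidin-3-yl]-2-methyl-4-oxobutanoate, via mixed pivalic anhydride 8 (not isolated)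
Conditions: PivCl, Et3N, THF, −20 °C; then LiCl, 7, −20 °C to rt
Reagents that add atoms: none
Why: N-Acylation of the oxazolidinone through the mixed pivalic anhydride (LiCl/Et3N protocol) should occur at the less hindered acyl carbon of the anhydride.

Step 6
Reactants: 9 tert-butyl (2S)-4-[(4S)-4-benzyl-2-oxo-1,3-oxazolidin-3-yl]-2-methyl-4-oxobutanoate (1.1 equiv); 3 15-oxohexadecanal
Product: 12 tert-butyl (2S,3S,4R)-3-{[(4S)-4-benzyl-2-oxo-1,3-oxazolidin-3-yl]carbonyl}-4-hydroxy-2-methyl-18-oxononadecanoate, via dibutylboron Z-enolate 10 (not isolated), via dibutylboron aldolate 11 (not isolated)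
Conditions: n-Bu2BOTf (1.05 equiv), i-Pr2NEt (1.2 equiv), CH2Cl2, 0 °C; then 3, −78 to 0 °C; pH 7 buffer, MeOH, 30 % H2O2, 0 °C
Reagents that add atoms: none
Why: In this Evans syn aldol the Z-boron enolate should react through a Zimmerman–Traxler chair in which the (S)-benzyl auxiliary shields one enolate face, setting C4 as S and C5 as R (chain positions 3 and 4), while the aldehyde reacts in preference to the ketone and the excess of 9 over Bu2BOTf leaves no boron triflate to enolise the methyl ketone.

Step 7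
Reactants: 12 tert-butyl (2S,3S,4R)-3-{[(4S)-4-benzyl-2-oxo-1,3-oxazolidin-3-yl]carbonyl}-4-hydroxy-2-methyl-18-oxononadecanoate
Product: 15 (4S)-4-benzyl-3-{[(2S,3S,4S)-4-methyl-5-oxo-2-(14-oxopentadecyl)oxolan-3-yl]carbonyl}-1,3-oxazolidin-2-one, via C5 triflate 13 (not isolated), via O-tert-butyl lactonium triflate 14 (not isolated)
Conditions: Tf2O (1.15 equiv), 2,6-lutidine (3 equiv), CH2Cl2, −78 to 0 °C
Reagents that add atoms: none
Why: Triflation of the C5 hydroxyl should give secondary triflate 13, the carbonyl oxygen of the tert-butyl ester on C2 then attacks C5 from the face opposite the leaving group, and the O-tert-butyl lactonium ion 14 collapses by loss of the tert-butyl cation as isobutene. The closest known reaction type is the invertive cyclisation of sulfonate-activated alcohols by the carbonyl oxygen of tert-butyl esters and tert-butyl carbamates (neighbouring-group participation with loss of isobutene), an SN2 relative of the Mitsunobu lactonisation. The oxolan-2-one ring is closed in the 5-exo-tet mode by forming the O1–C5 bond. C5 is the only stereocentre created, and its S configuration follows stereospecifically from inversion of the (R)-carbinol set by the aldol, which places the side chain cis to the C4 acyl group and trans to the C3 methyl; C3 and C4 are not touched. The step needs substitution to beat elimination, and the ester oxygen to beat the oxazolidinone oxygen and the ketone as partners for the electrophiles; the first is secured by −78 °C and a hindered weak base that cannot enolise the imide, the second by the five-membered transition state (the oxazolidinone would need a six-membered one) and by the much faster triflation of an alcohol than of a ketone.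

Step 8
Reactants: 15 (4S)-4-benzyl-3-{[(2S,3S,4S)-4-methyl-5-oxo-2-(14-oxopentadecyl)oxolan-3-yl]carbonyl}-1,3-oxazolidin-2-one
Product: 16 (2S,3S,4S)-4-methyl-5-oxo-2-(14-oxopentadecyl)oxolane-3-carboxylic acid
Conditions: LiOH, 30 % H2O2, THF/H2O 3:1, 0 °C; then aq. Na2SO3; 1 M HCl
Reagents that add atoms: hydrogen peroxide (as LiOOH), OO
Why: Lithium hydroperoxide should attack the exocyclic imide carbonyl selectively (Evans auxiliary cleavage), its low basicity should leave C4 and the lactone intact, and any ring-opened hydroxy acid recloses on acidification without touching the C5–O1 bond.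

Compound list
1 | 15-hydroxypentadecanoic acid | OCCCCCCCCCCCCCCC(=O)O | starting material
2 | 16-hydroxyhexadecan-2-one | CC(=O)CCCCCCCCCCCCCCO | intermediate
3 | 15-oxohexadecanal | CC(=O)CCCCCCCCCCCCCC=O | intermediate
4 | (2S)-4-methoxy-2-methyl-4-oxobutanoic acid | C[C@@H](CC(=O)OC)C(=O)O | starting material
5 | 1-tert-butyl 4-methyl (2S)-2-methylbutanedioate | C[C@@H](CC(=O)OC)C(=O)OC(C)(C)C | intermediate
6 | (3S)-4-tert-butoxy-3-methyl-4-oxobutanoic acid | C[C@@H](CC(=O)O)C(=O)OC(C)(C)C | intermediate
7 | (4S)-4-benzyl-1,3-oxazolidin-2-one | O=C1OC[C@H](Cc2ccccc2)N1 | starting material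
8 | mixed anhydride of 6 with pivalic acid | C[C@@H](CC(=O)OC(=O)C(C)(C)C)C(=O)OC(C)(C)C | intermediate (not isolated)
9 | tert-butyl (2S)-4-[(4S)-4-benzyl-2-oxo-1,3-oxazolidin-3-yl]-2-methyl-4-oxobutanoate | C[C@@H](CC(=O)N1[C@@H](Cc2ccccc2)COC1=O)C(=O)OC(C)(C)C | intermediate
10 | dibutylboron Z-enolate of 9 | CCCCB(CCCC)O/C(=C\[C@H](C)C(=O)OC(C)(C)C)N1[C@@H](Cc2ccccc2)COC1=O | intermediate (not isolated)
11 | dibutylboron aldolate (O-dibutylboryl derivative of 12) | CC(=O)CCCCCCCCCCCCC[C@@H](OB(CCCC)CCCC)[C@H]([C@H](C)C(=O)OC(C)(C)C)C(=O)N1[C@@H](Cc2ccccc2)COC1=O | intermediate (not isolated)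
12 | tert-butyl (2S,3S,4R)-3-{[(4S)-4-benzyl-2-oxo-1,3-oxazolidin-3-yl]carbonyl}-4-hydroxy-2-methyl-18-oxononadecanoate | CC(=O)CCCCCCCCCCCCC[C@@H](O)[C@H]([C@H](C)C(=O)OC(C)(C)C)C(=O)N1[C@@H](Cc2ccccc2)COC1=O | intermediate
13 | tert-butyl (2S,3S,4R)-3-{[(4S)-4-benzyl-2-oxo-1,3-oxazolidin-3-yl]carbonyl}-2-methyl-18-oxo-4-(trifluoromethanesulfonyloxy)nonadecanoate | CC(=O)CCCCCCCCCCCCC[C@@H](OS(=O)(=O)C(F)(F)F)[C@H]([C@H](C)C(=O)OC(C)(C)C)C(=O)N1[C@@H](Cc2ccccc2)COC1=O | intermediate (not isolated)
14 | O-tert-butyl lactonium triflate (2-tert-butoxy-4,5-dihydro-3H-furan-1-ium form of 15, 3S,4S,5S) | CC(=O)CCCCCCCCCCCCC[C@@H]1[O+]=C(OC(C)(C)C)[C@@H](C)[C@@H]1C(=O)N2[C@@H](Cc3ccccc3)COC2=O.[O-]S(=O)(=O)C(F)(F)F | intermediate (not isolated)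
15 | (4S)-4-benzyl-3-{[(2S,3S,4S)-4-methyl-5-oxo-2-(14-oxopentadecyl)oxolan-3-yl]carbonyl}-1,3-oxazolidin-2-one | CC(=O)CCCCCCCCCCCCC[C@@H]1OC(=O)[C@@H](C)[C@@H]1C(=O)N2[C@@H](Cc3ccccc3)COC2=O | intermediate
16 | (2S,3S,4S)-4-methyl-5-oxo-2-(14-oxopentadecyl)oxolane-3-carboxylic acid | CC(=O)CCCCCCCCCCCCC[C@@H]1OC(=O)[C@@H](C)[C@@H]1C(=O)O | target

Total step count: 8. Longest linear sequence: 6 steps (steps 3, 4, 5, 6, 7 and 8, from 4); the aldehyde branch (steps 1 and 2) joins at step 6.

Steps most likely to fail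

Step 7. The triflate may lose its leaving group by elimination (towards C4 or into the chain), or be intercepted by the oxazolidinone carbonyl or the base before the hindered ester oxygen closes the ring. The fallback sets out from 12 and comes back at 15. The alcohol is converted with MsCl/Et3N (CH2Cl2, −10 °C) into the isolable mesylate tert-butyl (2S,3S,4R)-3-{[(4S)-4-benzyl-2-oxo-1,3-oxazolidin-3-yl]carbonyl}-4-(methanesulfonyloxy)-2-methyl-18-oxononadecanoate F1. The tert-butyl ester is then cleaved with TFA (CH2Cl2, 0 °C) to the mesyloxy acid (2S,3S,4R)-3-{[(4S)-4-benzyl-2-oxo-1,3-oxazolidin-3-yl]carbonyl}-4-(methanesulfonyloxy)-2-methyl-18-oxononadecanoic acid F2. The free carboxylate (NaHCO3, DMF, rt) then displaces the mesylate in an SN2 lactonisation with inversion to give 15. Here the nucleophile is a carboxylate anion acting on a stable sulfonate, with no strongly electrophilic reagent present during ring closure.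

Step 6. The boron triflate/amine pair may enolise the methyl ketone, leading to self-condensation of the keto aldehyde, or boron coordination to the ketone may erode facial selectivity. The fallback sets out from 2 and comes back at 15, with the ketone masked first. Ethylene glycol and TsOH (cat.) in toluene with a Dean–Stark trap give 14-(2-methyl-1,3-dioxolan-2-yl)tetradecan-1-ol F3. Dess–Martin periodinane/NaHCO3 gives 14-(2-methyl-1,3-dioxolan-2-yl)tetradecanal F4. The same boron aldol with 9 gives tert-butyl (2S,3S,4R)-3-{[(4S)-4-benzyl-2-oxo-1,3-oxazolidin-3-yl]carbonyl}-4-hydroxy-2-methyl-17-(2-methyl-1,3-dioxolan-2-yl)heptadecanoate F5. Tf2O/2,6-lutidine gives (4S)-4-benzyl-3-({(2S,3S,4S)-4-methyl-2-[13-(2-methyl-1,3-dioxolan-2-yl)tridecyl]-5-oxooxolan-3-yl}carbonyl)-1,3-oxazolidin-2-one F6. PPTS in acetone/H2O then releases the ketone to give 15.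

Step 8. Base-mediated epimerisation at C4 towards the more stable 4,5-trans lactone, or β-elimination of the lactone oxygen, may occur during hydroperoxide cleavage. The fallback sets out from 15 and comes back at 16 under non-basic conditions. Lewis-acid transesterification (BnOH, Yb(OTf)3 cat., CH2Cl2, rt) gives benzyl (2S,3S,4S)-4-methyl-5-oxo-2-(14-oxopentadecyl)oxolane-3-carboxylate F7. Hydrogenolysis (H2, palladium on carbon Pd/C, EtOAc) then gives 16.

Further compounds
F1 | step 7 | tert-butyl (2S,3S,4R)-3-{[(4S)-4-benzyl-2-oxo-1,3-oxazolidin-3-yl]carbonyl}-4-(methanesulfonyloxy)-2-methyl-18-oxononadecanoate | CC(=O)CCCCCCCCCCCCC[C@@H](OS(C)(=O)=O)[C@H]([C@H](C)C(=O)OC(C)(C)C)C(=O)N1[C@@H](Cc2ccccc2)COC1=O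
F2 | step 7 | (2S,3S,4R)-3-{[(4S)-4-benzyl-2-oxo-1,3-oxazolidin-3-yl]carbonyl}-4-(methanesulfonyloxy)-2-methyl-18-oxononadecanoic acid | CC(=O)CCCCCCCCCCCCC[C@@H](OS(C)(=O)=O)[C@H]([C@H](C)C(=O)O)C(=O)N1[C@@H](Cc2ccccc2)COC1=O
F3 | step 6 | 14-(2-methyl-1,3-dioxolan-2-yl)tetradecan-1-ol | CC1(CCCCCCCCCCCCCCO)OCCO1
F4 | step 6 | 14-(2-methyl-1,3-dioxolan-2-yl)tetradecanal | CC1(CCCCCCCCCCCCCC=O)OCCO1
F5 | step 6 | tert-butyl (2S,3S,4R)-3-{[(4S)-4-benzyl-2-oxo-1,3-oxazolidin-3-yl]carbonyl}-4-hydroxy-2-methyl-17-(2-methyl-1,3-dioxolan-2-yl)heptadecanoate | CC1(CCCCCCCCCCCCC[C@@H](O)[C@H]([C@H](C)C(=O)OC(C)(C)C)C(=O)N2[C@@H](Cc3ccccc3)COC2=O)OCCO1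
F6 | step 6 | (4S)-4-benzyl-3-({(2S,3S,4S)-4-methyl-2-[13-(2-methyl-1,3-dioxolan-2-yl)tridecyl]-5-oxooxolan-3-yl}carbonyl)-1,3-oxazolidin-2-one | CC1(CCCCCCCCCCCCC[C@@H]2OC(=O)[C@@H](C)[C@@H]2C(=O)N3[C@@H](Cc4ccccc4)COC3=O)OCCO1
F7 | step 8 | benzyl (2S,3S,4S)-4-methyl-5-oxo-2-(14-oxopentadecyl)oxolane-3-carboxylate | CC(=O)CCCCCCCCCCCCC[C@@H]1OC(=O)[C@@H](C)[C@@H]1C(=O)OCc2ccccc2
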